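The first nucleophile stands to the second at 1.58 in the charge, so two nucleophiles sharing one species with a selectivity factor of one would give other capture product a statistical share of 38.8% of all that is captured. That share is the zero of the scale.

| flask | starting material | first nucleophile | second nucleophile | remark | time |
|---|---|---|---|---|---|
| north-east | 33 mM | 49.5 mM | 31.4 mM | run made earlier |  |
| north | 22 mM | 49.5 mM | 31.4 mM | run made earlier |  |
| south | 50 mM | 49.5 mM | 31.4 mM | run made earlier |  |
| south-east | 33 mM | 25 mM | 31.4 mM | run made earlier |  |
| elm | 33 mM | 49.5 mM | 31.4 mM | everything together at the start | 5.0 min |
| maple | 33 mM (fed, over 1.0 min) | 49.5 mM | 31.4 mM | all else is in the flask from the start; the feed brings no volume worth counting | 5.0 min |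
| birch | 33 mM | 49.5 mM | 31.4 mM (fed, over 1.0 min) | all else is in the flask from the start; the feed brings no volume worth counting | 5.0 min |

| run | time / min | target / % | other capture product / % |
|---|---|---|---|
| north-east | 0.833 | 38 | 6 |
| north-east | 1.50 | 48 | 9 |
| north-east | 2.50 | 55 | 8 |
| north-east | 3.00 | 54 | 9 |
| north | 1.00 | 46 | 5 |
| north | 2.00 | 58 | 9 |
| north | 3.00 | 59 | 5 |
| north | 4.00 | 61 | 9 |
| south | 0.500 | 26 | 7 |
| south | 1.33 | 42 | 9 |
| south | 2.50 | 45 | 8 |
| south | 4.00 | 44 | 9 |
| south-east | 0.500 | 19 | 12 |
| south-east | 1.33 | 38 | 13 |
| south-east | 2.50 | 44 | 14 |
| south-east | 4.00 | 46 | 13 |

(scatter of a reading: 1.5 percentage points)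



- the flask that comes out highest in share of target in target plus other capture product, or "all alike" when all lie within 1.5 percentage points (elm / maple / birch / all alike)
- share of target in target plus other capture product at the end, elm
- share of target in target plus other capture product at the end, maple
- share of target in target plus other capture product at the end, birch

The north-east run has elm's recipe, and its ledger is flat from 2.50 min. Of the starting material charged, the reading at 3.00 min books 54% as target and 9% as other capture product, and the unread rest is 37.0%. The asked share uses the first two entries, so other capture product holds 14.3% of the captured material. The overlap, this share divided by the statistical share, is 0.368. The south-east run gives 0.396 on a statistical share of 55.7%, so the overlap stays close while the zero moves.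

Target's rise reads as a lifetime of starting material of 0.685 min. If the overlap is the second nucleophile's lifetime over the sum of both lifetimes, that lifetime is 0.399 min. For first-order decays, a steady feed multiplies the overlap by one minus exp(−x), divided by x, where x is the feed time over the lifetime of the partner not fed. The factor is 0.366 for maple and 0.526 for birch. This reckoning gives elm 85.7%, birch 92.5% and maple 94.8%, the highest.

The forecast differs in choosing birch, with elm 87%, maple 89.5% and birch 96%, on the ground that “little second nucleophile is present while starting material lives”.

The flasks give maple as highest: elm 86.1%, maple 94.5%, birch 84.7%.

    intermediate → solvolysis product (k = 0.854 /s)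
    first nucleophile + intermediate → target (k = 244 /M/s)
    2 second nucleophile → homo dimer (k = 2.75 /M/s)
    second nucleophile → decomposed reagent (k = 0.0174 /s)
    starting material → intermediate (k = 0.0182 /s)
    starting material + target → side product (k = 0.349 /M/s)
    second nucleophile + intermediate → other capture product (k = 270 /M/s)

Read back, the overlap is 0.358 in elm, 0.142 in maple and 0.394 in birch, where the reckoning held 0.194. The feed lasts 1.1 lifetimes of starting material against everything charged and 1.04 lifetimes of second nucleophile by decomposition alone. At 1.00 min, birch holds 25.2% of its second nucleophile beside 27.8% of starting material, and maple 3.81% beside 58.0%. A birch flask with 120 mM of first nucleophile has a statistical share of 20.7%, so birch's overlap gives 91.8%, and that flask stands at 93.7%.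

Readings and results come from a simulation for substances that don't exist; scatter was added.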